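Readings and results come from a simulation for substances that don't exist; the scatter is artificial.

Late in the green run, at 15.0 min, the readings show 27.0% left-handed product against 9.7% right-handed product. The single-handed free catalyst is sorting a racemate, and the sorting can be put into one number.

| flask | left-handed substrate | right-handed substrate | reagent | free catalyst | racemization catalyst | added ligand | temperature | remark | time |
|---|---|---|---|---|---|---|---|---|---|
| green | 43 mM | 43 mM | 2.5 equiv | 0.43 mol% | 0.5 mol% | 1.6 mM | −20 °C | run made earlier |  |
| red | 43 mM | 43 mM | 2.5 equiv | 0.43 mol% | 2 mol% | 1.6 mM | 13 °C | run made earlier |  |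
| grey | 43 mM | 43 mM | 2.5 equiv | 0.43 mol% | 1 mol% | 2.4 mM | −20 °C | run made earlier |  |
| Thursday's | 43 mM | 43 mM | 2.50 equiv | 0.43 mol% | 1 mol% | 1.6 mM | −5 °C |  | 6.0 min |
| Tuesday's | 43 mM | 43 mM | 2.50 equiv | 0.43 mol% | 1 mol% | 1.6 mM | 25 °C |  | 6.0 min |
| Sunday's | 43 mM | 43 mM | 2.50 equiv | 0.43 mol% | 1 mol% | 1.6 mM | −35 °C |  | 6.0 min |

| run | time / min | left-handed product / % | right-handed product / % |
|---|---|---|---|
| green | 1.00 | 2.8 | 0.7 |
| green | 2.00 | 5.8 | 0.3 |
| green | 3.00 | 6.3 | 1.2 |
| green | 4.00 | 9.9 | 4.1 |
| green | 6.00 | 14.2 | 6.2 |
| green | 10.0 | 22.3 | 7.6 |
| green | 15.0 | 27.0 | 9.7 |
| red | 0.167 | 4.7 | 0.6 |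
| red | 0.417 | 8.4 | 3.3 |
| red | 0.833 | 15.9 | 6.0 |
| red | 1.33 | 21.0 | 8.9 |
| red | 1.50 | 21.2 | 8.2 |
| red | 2.50 | 29.5 | 14.0 |
| red | 3.00 | 34.2 | 13.4 |
| grey | 3.00 | 8.6 | 1.3 |
| grey | 6.00 | 14.5 | 4.5 |
| grey | 8.00 | 16.9 | 4.9 |
| grey | 12.0 | 23.5 | 9.1 |
| grey | 15.0 | 26.9 | 10.4 |

(standard deviation of a reading: 1 percentage point)

- free catalyst is single-handed; left-handed substrate and right-handed substrate are mirror images of each other, charged as a racemate, each of them at the stated concentration
- the numbers in the tables scatter by 1 percentage point (one standard deviation)
- reactions considered so far: reagent + free catalyst + left-handed substrate -> free catalyst + left-handed product; reagent + free catalyst + right-handed substrate -> free catalyst + right-handed product; left-handed substrate + racemization catalyst <-> right-handed substrate + racemization catalyst; racemization catalyst + added ligand <-> idle complex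

- the best flask by share of left-handed product in all that became left-handed product or right-handed product; "all alike" if 1.5 percentage points covers them all (Thursday's / Tuesday's / Sunday's / all alike)
- share of left-handed product in all that became left-handed product or right-handed product, Thursday's
- share of left-handed product in all that became left-handed product or right-handed product, Tuesday's
- share of left-handed product in all that became left-handed product or right-handed product, Sunday's

Each substrate is half the charge, so doubling a product reading gives that product as a part of its substrate's charge. Without racemization, each substrate decays by its own constant under the same reagent and free catalyst. The logarithm of what is left of the left-handed substrate, over the same logarithm for the right-handed substrate, is then the ratio of the two constants. The last green reading, with racemization set aside and with its scatter, gives s = 3.60, the selectivity factor.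

Time: with s held and no racemization, the share of left-handed product starts at s/(1 + s), which is 78.3%, and falls as conversion grows. Green reads 73.6% at its last reading, less than that start.

Racemization catalyst: by hand, it feeds right-handed substrate back to left-handed and holds the share up. Grey carries twice the loading of green, yet its last share is 72.1%.

Added ligand: by hand, it takes racemization catalyst into idle complex. Grey raises it to 2.4 mM together with the catalyst, so these readings do not separate the two.

Temperature: by hand, warming speeds conversion. At 3.00 min, red at 13 °C has made 47.6% of product, more than the 7.50% of green at −20 °C. Red also carries 2 mol% of racemization catalyst against 0.5 mol% in green, so these runs differ in two settings. The ratio of logarithms at that red reading is 3.69.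

The reckoning here holds s at 3.60 and ranks the flasks by conversion at 6.0 min. Sunday's stays near 78.3%, Tuesday's comes lowest, and Thursday's falls between.

The forecast names Sunday's, with 72% for Thursday's, 62% for Tuesday's and 81% for Sunday's. Of the fall of the share in green and grey it says: “That fall is about what plain kinetic resolution gives”. Its Sunday's figure stands above the 78.3% reckoned here.

    reagent + free catalyst + left-handed substrate → free catalyst + left-handed product (k = 680 /M²/s, Ea = 36.0 kJ/mol)
    reagent + free catalyst + right-handed substrate → free catalyst + right-handed product (k = 260 /M²/s, Ea = 40.0 kJ/mol)
    left-handed substrate + racemization catalyst ⇌ right-handed substrate + racemization catalyst, rate k3*[racemization catalyst]*[left-handed substrate] forward; the back reaction follows from the equilibrium constant (k = 4.80 /M/s, Ea = 38.0 kJ/mol)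
    racemization catalyst + added ligand ⇌ idle complex (K = 14000 /M, k = 12.0 /M/s, Ea = 37.0 kJ/mol, ΔH = −71.0 kJ/mol)
    (constants at 25 °C)

The best flask is Sunday's, at 79.0%, against 71.3% for Thursday's and 60.4% for Tuesday's. At 2.87 min in Sunday's, left-handed substrate goes to product 8.4 times as fast as it passes into right-handed substrate, counting the forward step alone. The ratio of logarithms, applied to what is left in Sunday's, reads 3.83, beside the 3.60 of green. In Tuesday's, 8.0% of the left-handed substrate and 35% of the right-handed substrate are left at 6.00 min, and the same ratio reads 2.38.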